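## Analysis of the target

The target (15) is a flavanone in which benzene ring A (C4a, C5 to C8, C8a) is fused to the dihydropyranone ring C (O1, C2, C3, C4), and C2 carries the 4-hydroxyphenyl ring B. Ring A is substituted everywhere except C8: a hydroxyl on C5, the 3-methylbut-2-enyl (prenyl) chain on C6 and a methoxy group on C7. The only stereocentre is C2, of S configuration; it is benzylic, bears the ring oxygen and lies beta to the C4 ketone, so it can be lost by reversible opening of ring C to the 2'-hydroxychalcone, most easily under base and helped by the para hydroxyl of ring B. The prenyl alkene sits ortho to the C5 hydroxyl, so acid closes it to a 2,2-dimethylchroman, and it rules out hydrogenation, ozonolysis and strong electrophiles. The difficulty is twofold: the prenyl group must go to C6 and not C8, which amounts to telling apart the two oxygen atoms O1 and O5 that flank C4a, and C2 must be set and carried intact to the end. The strategy rests on the C3–C4 bond: with C4 written as a 1-silyloxyvinyl group on C4a and C3 as the inner carbon of a vinyl group on C2, ring C becomes a 4-silyloxy-2H-chromene that metathesis can close. The open form of that ring is a branched allylic aryl ether at O1, the product type of asymmetric allylic etherification.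

## Retrosynthetic reasoning

15 from 14. No skeletal bond is cut. The C4 ketone is traced back to its silyl enol ether and the two phenols to silyl ethers, so that the racemisable flavanone exists only in the last flask, where a buffered acidic fluoride source generates it without ever forming a phenoxide.

14 from 13. The C3=C4 bond is cut. It is the only bond of ring C whose two carbons can both be ends of terminal alkenes: C4 as the enol ether of an acetyl group on C4a, C3 as the vinyl group of an allylic ether on O1. The cut leaves O1–C2 intact as an allylic C–O bond, so C2 can be made earlier by an intermolecular catalytic reaction. The forward step must make a ruthenium alkylidene at the vinyl group add to a crowded, electron-rich 1,1-disubstituted enol ether while leaving the prenyl alkene alone; the two terminal CH2 groups leave together as a gas. The open-chain compounds 11 to 13 are aryl methyl ketone derivatives and not beta-aryloxy ketones, so they have no elimination pathway; after closure the enol ether of 14 keeps that pathway shut until the final step.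

13 from 11 (through 12). The silicon groups on O5 and on the enol oxygen are removed in thought, leaving the hydrogen-bonded phenol and methyl ketone of 11. Forward, one silyl triflate and an amine must silylate a hindered phenol and then enolise the only enolisable position, without ionising the benzylic allylic ether.

11 from 6 and 10. The O1–C2 bond is cut. The forward reaction is an iridium-catalysed allylic etherification that has to deliver the branched ether, the S configuration, and the right one of the two phenols of 6. The phenol between the acetyl and prenyl groups is shielded and locked in a hydrogen bond to the ketone; the phenol next to the free ring position is the one expected to react. Cutting here, with 6 already prenylated, puts the O1/O5 distinction on steric grounds.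

6 from 4 (through 5), and 4 from 3 and 2. The bond between C6 and the prenyl CH2 is cut as an aromatic Claisen rearrangement of the tertiary allyl ether 4. The shift ends on the single unsubstituted ortho carbon and turns the 1,1-dimethylallyl group on oxygen into the 3,3-dimethylallyl group on carbon, which direct C-prenylation would not do selectively. Ether 4 comes from the symmetrical diol 3, where no choice between phenols is needed, and carbonate 2 with zerovalent palladium. The prenyl group is installed before the chiral ether on purpose: zerovalent palladium would re-ionise a branched allylic aryl ether, and the heat of the Claisen step would rearrange it.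

10 from 7 (through 8 and 9), and 2 from 1. These are functional group changes only: phenol protection, ester reduction and carbonate formation on the cinnamate side, and carbonate formation on the tertiary alcohol.

## Alternatives that were turned down

Alternative 1: Ring A is taken apart at C8–C8a and C4a–C5. Forward, the trioxygenated diene 1,3-dimethoxy-2-(3-methylbut-2-enyl)-1-(trimethylsilyloxy)buta-1,3-diene A3 would add across the C5=C6 alkene of the enantiopure dihydropyranone (S)-2-[4-(tert-butyldimethylsilyloxy)phenyl]-5-(phenylsulfinyl)-2,3-dihydro-4H-pyran-4-one A2. Loss of the sulfinyl group as its sulfenic acid and collapse of the ketene acetal would then aromatise the adduct to the (S)-4'-O-(tert-butyldimethylsilyl) derivative A1 of the target. A1 is one desilylation away from 15.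
- For: all four substituents of ring A arrive in one regiodefined operation, and the O1/O5 question never arises on the way to A1. On that point it is stronger than the chosen route, whose step 7 must pick one of two phenols.
- Against: the alkene of A2 is the donor-substituted alkene of a vinylogous ester and is a reluctant dienophile even with the sulfinyl group. One new bond joins a carbon bearing both sulfinyl and acyl groups to the fully substituted ketene acetal terminus of A3. A3 is a hydrolytically fragile, tetrasubstituted ketene silyl acetal. A2 needs an asymmetric hetero-Diels–Alder reaction, a sulfenylation and an oxidation of its own, and it carries C2 beta to a ketone throughout a thermal step, with ring opening available.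
- Comparison: the step count to A1 is no lower. The chosen route buys ring A ready-made and confines its risk to a ring closure that has no stereochemical task.

Alternative 2: The cuts are C4a–C8a and C5–C6. Forward, the pyridazine ring of (S)-5-[4-(tert-butyldimethylsilyloxy)phenyl]-1-methoxy-5-{[5-methoxy-6-(3-methylbut-2-enyl)pyridazin-3-yl]oxy}pent-1-yn-3-one A5 would act as the diene towards its tethered alkyne. The bicyclic adduct would expel its N=N bridge as nitrogen gas and leave (S)-5,7-dimethoxy-6-prenyl-4'-(tert-butyldimethylsilyloxy)flavanone A4.
- For: rings A and C form in one irreversible operation, and the tether of A5 fixes the ring A substitution pattern with no phenol differentiation. In bonds formed per step it is stronger than the chosen route.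
- Against: pyridazines are poor dienes and the push-pull alkyne is not a matched partner, so temperatures well above 150 °C are to be expected. At such temperatures the beta-(heteroaryloxy) ketone of A5 can lose its heteroaryloxy group by beta-elimination and destroy C2. A4 still carries a C5 methyl ether, and cleaving it beside the C7 methoxy group needs a Lewis acid of the BX3 or AlX3 type, which also cyclises the prenyl group onto O5. The trisubstituted pyridazine ring of A5 is a lengthy heterocycle synthesis.
- Comparison: the chosen route stays at or below about 110 °C and uses no strong Lewis acid once the prenyl group is in place.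

Alternative 3: The cut is C2–C3, with C2 created in the same event. Forward, a chiral divalent rhodium tetracarboxylate of the Rh2(O2CR*)4 type would decompose 2-diazo-1-{2-[4-(tert-butyldimethylsilyloxy)benzyloxy]-6-(tert-butyldimethylsilyloxy)-4-methoxy-5-(3-methylbut-2-enyl)phenyl}ethanone A7. The carbenoid at C3 would insert into one of the two enantiotopic benzylic C–H bonds of A7 to give (S)-5,4'-bis(tert-butyldimethylsilyloxy)-7-methoxy-6-prenylflavanone A6.
- For: ring and stereocentre come from the achiral precursor A7 in one catalytic step. The ether of A7 is made by simple alkylation, the stereocentre is made last so nothing upstream can erode it, and A6 is one deprotection from the target. In step economy around ring C it is stronger than the chosen route.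
- Against: carbenoids from diazomethyl ketones are the least selective class. The insertion must form a six-membered ring against the intrinsic preference for five. The ether oxygen of A7 is placed to give a five-membered oxonium ylide, whose benzyl shift would close the five-membered ring instead. The electron-rich ring B and the prenyl alkene are further carbenoid traps, and enantioselectivity in such insertions is usually moderate. The two phenols must still be told apart, and A7 needs a hindered benzoic acid precursor that none of the chosen starting materials provides.
- Comparison: the chosen strategy splits the two tasks. The configuration comes from an allylic substitution with a well-understood sense and level of induction, and the ring closure has no selectivity burden beyond chemoselectivity.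

Key step: step 9

Assumption: the ligand L is (Sa,S,S)-O,O'-(1,1'-binaphthalene-2,2'-diyl) N,N-bis(1-phenylethyl)phosphoramidite, taken to give the S branched ether by the usual sense of induction of this ligand class with heteroatom nucleophiles on cinnamyl carbonates; if the sense were opposite for this aryloxide, the mirror-image ligand would be used with no other change.

## Route

Step 1
Reactants: 1 2-methylbut-3-en-2-ol
Product: 2 tert-butyl 2-methylbut-3-en-2-yl carbonate
Conditions: n-BuLi, THF, −78 °C; then Boc2O, −78 °C to rt
Reagents that add atoms: di-tert-butyl dicarbonate, CC(C)(C)OC(=O)OC(=O)OC(C)(C)C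
Why: O-acylation of the lithium alkoxide of a tertiary allylic alcohol by the dicarbonate; at low temperature neither elimination nor allylic transposition should compete.

Step 2
Reactants: 3 1-(2,6-dihydroxy-4-methoxyphenyl)ethanone (2',6'-dihydroxy-4'-methoxyacetophenone); 2 tert-butyl 2-methylbut-3-en-2-yl carbonate
Product: 4 1-[2-hydroxy-4-methoxy-6-(2-methylbut-3-en-2-yloxy)phenyl]ethanone
Conditions: 2 (1.05 equiv), Pd(PPh3)4 (3 mol%), THF, 0 °C
Reagents that add atoms: none
Why: Tsuji–Trost-type allylic etherification: zerovalent palladium ionises 2 to the cationic (1,1-dimethylallyl)Pd(PPh3)2 complex and tert-butoxide, which deprotonates one phenol, and at 0 °C the aryloxide should attack the more substituted terminus to give the tertiary ether as the kinetic product. The second phenol remains hydrogen-bonded to the ketone and hindered by the new tertiary ether, so mono-etherification of the symmetrical diol should prevail.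

Step 3
Reactants: 4 1-[2-hydroxy-4-methoxy-6-(2-methylbut-3-en-2-yloxy)phenyl]ethanone
Product: 6 1-[2,6-dihydroxy-4-methoxy-3-(3-methylbut-2-enyl)phenyl]ethanone, via Claisen ortho-dienone 5 (not isolated)
Conditions: PhMe, 110 °C
Reagents that add atoms: none
Why: Aromatic Claisen rearrangement: the [3,3] shift delivers the allyl unit to the one unsubstituted ortho carbon with allylic inversion, so the 1,1-dimethylallyl group on oxygen becomes a 3,3-dimethylallyl chain on carbon, and dienone 5 tautomerises to phenol 6. The other ortho carbon carries the acetyl group, so a dienone formed there cannot rearomatise and should not compete, and tertiary allyl ethers rearrange at this moderate temperature.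

Step 4
Reactants: 7 methyl (E)-3-(4-hydroxyphenyl)prop-2-enoate (methyl 4-hydroxycinnamate)
Product: 8 methyl (E)-3-[4-(tert-butyldimethylsilyloxy)phenyl]prop-2-enoate
Conditions: TBSCl, imidazole, DMF, rt
Reagents that add atoms: tert-butyldimethylsilyl chloride, CC(C)(C)[Si](C)(C)Cl
Why: Standard silylation of an unhindered phenol with imidazole as base and nucleophilic catalyst.

Step 5
Reactants: 8 methyl (E)-3-[4-(tert-butyldimethylsilyloxy)phenyl]prop-2-enoate
Product: 9 (E)-3-[4-(tert-butyldimethylsilyloxy)phenyl]prop-2-en-1-ol
Conditions: i-Bu2AlH (2.2 equiv), CH2Cl2, −78 °C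
Reagents that add atoms: none
Why: 1,2-Reduction of a conjugated ester to the allylic alcohol by i-Bu2AlH; the aryl silyl ether and the alkene geometry are not affected at −78 °C.

Step 6
Reactants: 9 (E)-3-[4-(tert-butyldimethylsilyloxy)phenyl]prop-2-en-1-ol
Product: 10 (E)-3-[4-(tert-butyldimethylsilyloxy)phenyl]prop-2-enyl methyl carbonate
Conditions: ClCO2Me, pyridine, CH2Cl2, 0 °C
Reagents that add atoms: methyl chloroformate, COC(=O)Cl
Why: Acylation of a primary allylic alcohol with a chloroformate; the linear methyl carbonate is the usual electrophile for iridium-catalysed allylic substitution.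

Step 7
Reactants: 6 1-[2,6-dihydroxy-4-methoxy-3-(3-methylbut-2-enyl)phenyl]ethanone; 10 (E)-3-[4-(tert-butyldimethylsilyloxy)phenyl]prop-2-enyl methyl carbonate
Product: 11 (S)-1-{6-[1-(4-tert-butyldimethylsilyloxyphenyl)prop-2-enyloxy]-2-hydroxy-4-methoxy-3-(3-methylbut-2-enyl)phenyl}ethanone
Conditions: 6 (1.2 equiv), LiN(SiMe3)2 (1.2 equiv), THF, 0 °C; then 10 and catalyst preformed from [Ir(cod)Cl]2 (2 mol%), L (4 mol%) and n-PrNH2 (THF, 50 °C), THF, rt
Reagents that add atoms: none
Why: Iridium-catalysed asymmetric allylic etherification: the carbonate adds oxidatively to the cyclometalated monovalent iridium phosphoramidite complex, and the lithium aryloxide attacks the aryl-substituted terminus of the allyl ligand anti to the metal, which gives the branched ether with the C2 configuration fixed by the ligand. Of the two phenols of 6, the one between the acetyl and prenyl groups is shielded and held in a hydrogen bond to the ketone, so the oxygen next to the free ring position (the future O1) should be etherified. The reaction is stopped at full conversion of 10 so that the product is not re-ionised.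

Step 8
Reactants: 11 (S)-1-{6-[1-(4-tert-butyldimethylsilyloxyphenyl)prop-2-enyloxy]-2-hydroxy-4-methoxy-3-(3-methylbut-2-enyl)phenyl}ethanone
Product: 13 (S)-1-(tert-butyldimethylsilyloxy)-1-{6-[1-(4-tert-butyldimethylsilyloxyphenyl)prop-2-enyloxy]-2-(tert-butyldimethylsilyloxy)-4-methoxy-3-(3-methylbut-2-enyl)phenyl}ethene, via aryl silyl ether ketone 12 (not isolated)
Conditions: TBSOTf (3 equiv), Et3N (5 equiv), CH2Cl2, 0 °C to rt; chromatography on Et3N-deactivated silica
Reagents that add atoms: tert-butyldimethylsilyl trifluoromethanesulfonate, CC(C)(C)[Si](C)(C)OS(=O)(=O)C(F)(F)F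
Why: The silyl triflate first silylates the phenol to 12, then activates the ketone oxygen so that triethylamine removes a methyl proton (soft enolisation), giving the only possible enol ether. The excess amine keeps the medium basic, so the poorly basic aryl ether oxygen should not be silylated and the benzylic allylic ether should not ionise.

Step 9
Reactants: 13 (S)-1-(tert-butyldimethylsilyloxy)-1-{6-[1-(4-tert-butyldimethylsilyloxyphenyl)prop-2-enyloxy]-2-(tert-butyldimethylsilyloxy)-4-methoxy-3-(3-methylbut-2-enyl)phenyl}ethene
Product: 14 (S)-4,5-bis(tert-butyldimethylsilyloxy)-2-[4-(tert-butyldimethylsilyloxy)phenyl]-7-methoxy-6-(3-methylbut-2-enyl)-2H-chromene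
Conditions: (H2IMes)(PCy3)Cl2Ru=CHPh (second-generation Grubbs catalyst, 10 mol%), PhMe (0.005 M), 60 °C, Ar sparge, dark, base-washed glassware
Reagents that add atoms: none
Why: Ring-closing metathesis: after phosphine loss the catalyst initiates at the monosubstituted vinyl group and places the ruthenium alkylidene on the future C3; this adds in a [2+2] sense to the 1-silyloxyvinyl group, with ruthenium on its CH2 terminus and C3 on C4, and cycloreversion releases 14 and Ru=CH2, which carries the chain while ethylene is swept out. The closest known reaction types are the closure of silyl enol ethers onto terminal alkenes to cyclic silyl enol ethers and the closure of 2-allyloxystyrenes to 2H-chromenes, both with this catalyst. Ring C is closed as a six-membered ring through an endocyclic C3=C4 bond, the two reacting groups being held ortho to each other by C4a and C8a. No stereocentre is formed; C2 comes from step 7 and none of its bonds takes part in the mechanism. The step needs chemoselectivity against the prenyl alkene, which its trisubstituted, gem-dimethyl-terminated structure secures, since the bulky alkylidene does not engage it and no ring of normal size could form through it. Dimerisation through the vinyl group is held back by high dilution, and any such dimer can re-enter the cycle. The electron-rich 1,1-disubstituted enol ether is the slow partner and is reached only intramolecularly, which is why initiation at the vinyl group is the productive order. Moderate temperature and exclusion of light and acid are chosen because 14 is an acid-labile enol ether and a 2H-chromene that could open electrocyclically at O1–C2.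

Step 10
Reactants: 14 (S)-4,5-bis(tert-butyldimethylsilyloxy)-2-[4-(tert-butyldimethylsilyloxy)phenyl]-7-methoxy-6-(3-methylbut-2-enyl)-2H-chromene
Product: 15 (S)-5-hydroxy-2-(4-hydroxyphenyl)-7-methoxy-6-(3-methylbut-2-enyl)chroman-4-one
Conditions: HF·pyridine, pyridine, THF, 0 °C to rt
Reagents that add atoms: none
Why: Fluoride-mediated cleavage of the enol and the two aryl silyl ethers; the freed enol is protonated at C3 to give the C4 ketone, which the C5 hydroxyl then hydrogen-bonds. The buffered acidic medium never forms a phenoxide, so ring C should not open and C2 should not racemise, and it is too weakly acidic to cyclise the prenyl group onto O5.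

## Compound list

1 | 2-methylbut-3-en-2-ol | CC(C)(O)C=C | starting material
2 | tert-butyl 2-methylbut-3-en-2-yl carbonate | C=CC(C)(C)OC(=O)OC(C)(C)C | intermediate
3 | 1-(2,6-dihydroxy-4-methoxyphenyl)ethanone | CC(=O)c1c(O)cc(OC)cc1O | starting material
4 | 1-[2-hydroxy-4-methoxy-6-(2-methylbut-3-en-2-yloxy)phenyl]ethanone | CC(=O)c1c(O)cc(OC)cc1OC(C)(C)C=C | intermediate
5 | 2-acetyl-3-hydroxy-5-methoxy-6-(3-methylbut-2-enyl)cyclohexa-2,4-dien-1-one (transient, C6 configuration undefined) | CC(=O)C1=C(O)C=C(OC)C(CC=C(C)C)C1=O | intermediate
6 | 1-[2,6-dihydroxy-4-methoxy-3-(3-methylbut-2-enyl)phenyl]ethanone | CC(=O)c1c(O)cc(OC)c(CC=C(C)C)c1O | intermediate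
7 | methyl (E)-3-(4-hydroxyphenyl)prop-2-enoate | COC(=O)/C=C/c1ccc(O)cc1 | starting material
8 | methyl (E)-3-[4-(tert-butyldimethylsilyloxy)phenyl]prop-2-enoate | COC(=O)/C=C/c1ccc(O[Si](C)(C)C(C)(C)C)cc1 | intermediate
9 | (E)-3-[4-(tert-butyldimethylsilyloxy)phenyl]prop-2-en-1-ol | OC/C=C/c1ccc(O[Si](C)(C)C(C)(C)C)cc1 | intermediate
10 | (E)-3-[4-(tert-butyldimethylsilyloxy)phenyl]prop-2-enyl methyl carbonate | COC(=O)OC/C=C/c1ccc(O[Si](C)(C)C(C)(C)C)cc1 | intermediate
11 | (S)-1-{6-[1-(4-tert-butyldimethylsilyloxyphenyl)prop-2-enyloxy]-2-hydroxy-4-methoxy-3-(3-methylbut-2-enyl)phenyl}ethanone | CC(=O)c1c(O)c(CC=C(C)C)c(OC)cc1O[C@@H](C=C)c1ccc(O[Si](C)(C)C(C)(C)C)cc1 | intermediate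
12 | (S)-1-{6-[1-(4-tert-butyldimethylsilyloxyphenyl)prop-2-enyloxy]-2-(tert-butyldimethylsilyloxy)-4-methoxy-3-(3-methylbut-2-enyl)phenyl}ethanone | CC(=O)c1c(O[Si](C)(C)C(C)(C)C)c(CC=C(C)C)c(OC)cc1O[C@@H](C=C)c1ccc(O[Si](C)(C)C(C)(C)C)cc1 | intermediate
13 | (S)-1-(tert-butyldimethylsilyloxy)-1-{6-[1-(4-tert-butyldimethylsilyloxyphenyl)prop-2-enyloxy]-2-(tert-butyldimethylsilyloxy)-4-methoxy-3-(3-methylbut-2-enyl)phenyl}ethene (the tert-butyldimethylsilyl enol ether of 12) | C=C(O[Si](C)(C)C(C)(C)C)c1c(O[Si](C)(C)C(C)(C)C)c(CC=C(C)C)c(OC)cc1O[C@@H](C=C)c1ccc(O[Si](C)(C)C(C)(C)C)cc1 | intermediate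
14 | (S)-4,5-bis(tert-butyldimethylsilyloxy)-2-[4-(tert-butyldimethylsilyloxy)phenyl]-7-methoxy-6-(3-methylbut-2-enyl)-2H-chromene | COc1cc2c(c(O[Si](C)(C)C(C)(C)C)c1CC=C(C)C)C(O[Si](C)(C)C(C)(C)C)=C[C@@H](c1ccc(O[Si](C)(C)C(C)(C)C)cc1)O2 | intermediate
15 | (S)-5-hydroxy-2-(4-hydroxyphenyl)-7-methoxy-6-(3-methylbut-2-enyl)chroman-4-one | COc1cc2c(c(O)c1CC=C(C)C)C(=O)C[C@@H](c1ccc(O)cc1)O2 | target

## Step count and least certain steps

Total: 10 steps. Longest linear sequence: 7 steps (steps 1, 2, 3, 7, 8, 9, 10 from 1, or steps 4, 5, 6, 7, 8, 9, 10 from 7).

Step 9 (key step). The most likely failure is that the twisted, doubly ortho-flanked enol ether accepts the alkylidene too slowly. The resting catalyst then decays to ruthenium hydride species that move the vinyl double bond into conjugation with O1 and erase C2, or the substrate dimerises through its vinyl group. Slow thermal opening of the product at O1–C2 would also erode the configuration. The fallback changes how the enol ether is presented; it sets out from 11 and returns at 15. Treatment of 11 with t-Bu2Si(OTf)2 and Et3N in CH2Cl2 at 0 °C should bridge O5 and the enol oxygen and give (S)-2,2-di-tert-butyl-5-{1-[4-(tert-butyldimethylsilyloxy)phenyl]prop-2-enyloxy}-7-methoxy-4-methylidene-8-(3-methylbut-2-enyl)-4H-1,3,2-benzodioxasiline F1. The six-membered silylene ring holds the enol ether in the plane of ring A, points its CH2 group toward the allylic ether, and replaces two bulky silyl groups by one that is tied back. Metathesis of F1 with (H2IMes)(PCy3)Cl2Ru=CHPh in toluene should then give the silylene-bridged (S)-2-[4-(tert-butyldimethylsilyloxy)phenyl]-7-methoxy-6-(3-methylbut-2-enyl)-2H-chromene-4,5-diol cyclic di-tert-butylsilanediyl ether F2, and HF·pyridine with pyridine in THF should convert F2 into 15.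

Step 7. Three processes may interfere: etherification at the wrong phenol, isomerisation of the branched ether to the linear cinnamyl ether, and loss of enantiopurity. The last two arise from re-ionisation of a product whose leaving group is an acyl-stabilised aryloxide and whose cation is stabilised by the silyloxyphenyl ring. The fallback fixes the choice of phenol with a temporary protecting group; it sets out from 4 and returns at 12. Allyl bromide and K2CO3 in DMF should give 1-[2-(allyloxy)-4-methoxy-6-(2-methylbut-3-en-2-yloxy)phenyl]ethanone F3. Heating in toluene at 110 °C should rearrange only the tertiary ether, the simple allyl ether needing a far higher temperature, to give 1-[2-(allyloxy)-6-hydroxy-4-methoxy-5-(3-methylbut-2-enyl)phenyl]ethanone F4. TBSCl and imidazole in DMF should give 1-[2-(allyloxy)-6-(tert-butyldimethylsilyloxy)-4-methoxy-5-(3-methylbut-2-enyl)phenyl]ethanone F5. Pd(PPh3)4 with morpholine in THF should then remove the allyl group to give 1-[6-(tert-butyldimethylsilyloxy)-2-hydroxy-4-methoxy-5-(3-methylbut-2-enyl)phenyl]ethanone F6, which has a single free phenol. Etherification of F6 with 10 under the conditions of step 7 should give 12, and step 8 then only has to form the enol ether.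

Step 8. The silyl triflate may ionise the benzylic allylic ether before the amine intercepts it, the hindered phenol may silylate incompletely, or the enol ether may hydrolyse during isolation. The fallback replaces electrophilic activation by enolate chemistry; it sets out from 11 and returns at 13 with no new compound. TBSCl, imidazole and DMAP in DMF should give 12, which is isolated; KN(SiMe3)2 in THF at −78 °C followed by TBSCl should then trap the potassium enolate on oxygen to give 13.

Step 2. The tertiary ether may equilibrate to the linear prenyl ether through repeated ionisation by zerovalent palladium, both phenols may be etherified, or the electron-rich ring may be allylated on carbon. The fallback avoids allyl palladium chemistry; it sets out from 3 and returns at 4. 3-Chloro-3-methylbut-1-yne with catalytic CuCl2·2H2O and DBU in MeCN at 0 °C should give 1-[2-hydroxy-4-methoxy-6-(2-methylbut-3-yn-2-yloxy)phenyl]ethanone F7. Semi-hydrogenation with H2 over Pd/CaCO3 poisoned with Pb(OAc)2 and quinoline in EtOAc should then give 4.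

## Further compounds

F1 | step 9 | (S)-2,2-di-tert-butyl-5-{1-[4-(tert-butyldimethylsilyloxy)phenyl]prop-2-enyloxy}-7-methoxy-4-methylidene-8-(3-methylbut-2-enyl)-4H-1,3,2-benzodioxasiline | C=C1O[Si](C(C)(C)C)(C(C)(C)C)Oc2c(CC=C(C)C)c(OC)cc(O[C@@H](C=C)c3ccc(O[Si](C)(C)C(C)(C)C)cc3)c12
F2 | step 9 | (S)-2-[4-(tert-butyldimethylsilyloxy)phenyl]-7-methoxy-6-(3-methylbut-2-enyl)-2H-chromene-4,5-diol cyclic di-tert-butylsilanediyl ether | COc1cc2c3c(c1CC=C(C)C)O[Si](C(C)(C)C)(C(C)(C)C)OC3=C[C@@H](c1ccc(O[Si](C)(C)C(C)(C)C)cc1)O2
F3 | step 7 | 1-[2-(allyloxy)-4-methoxy-6-(2-methylbut-3-en-2-yloxy)phenyl]ethanone | CC(=O)c1c(OCC=C)cc(OC)cc1OC(C)(C)C=C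
F4 | step 7 | 1-[2-(allyloxy)-6-hydroxy-4-methoxy-5-(3-methylbut-2-enyl)phenyl]ethanone | CC(=O)c1c(OCC=C)cc(OC)c(CC=C(C)C)c1O
F5 | step 7 | 1-[2-(allyloxy)-6-(tert-butyldimethylsilyloxy)-4-methoxy-5-(3-methylbut-2-enyl)phenyl]ethanone | CC(=O)c1c(OCC=C)cc(OC)c(CC=C(C)C)c1O[Si](C)(C)C(C)(C)C
F6 | step 7 | 1-[6-(tert-butyldimethylsilyloxy)-2-hydroxy-4-methoxy-5-(3-methylbut-2-enyl)phenyl]ethanone | CC(=O)c1c(O)cc(OC)c(CC=C(C)C)c1O[Si](C)(C)C(C)(C)C
F0 | step 8 | none | none
F7 | step 2 | 1-[2-hydroxy-4-methoxy-6-(2-methylbut-3-yn-2-yloxy)phenyl]ethanone | CC(=O)c1c(O)cc(OC)cc1OC(C)(C)C#C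
A1 | alternative 1 | (S)-4'-O-(tert-butyldimethylsilyl) derivative of the target | COc1cc2c(c(O)c1CC=C(C)C)C(=O)C[C@@H](c1ccc(O[Si](C)(C)C(C)(C)C)cc1)O2
A2 | alternative 1 | (S)-2-[4-(tert-butyldimethylsilyloxy)phenyl]-5-(phenylsulfinyl)-2,3-dihydro-4H-pyran-4-one (configuration at sulfur undefined) | O=C1C[C@@H](c2ccc(O[Si](C)(C)C(C)(C)C)cc2)OC=C1S(=O)c1ccccc1
A3 | alternative 1 | 1,3-dimethoxy-2-(3-methylbut-2-enyl)-1-(trimethylsilyloxy)buta-1,3-diene | COC(=C)C(CC=C(C)C)=C(OC)O[Si](C)(C)C
A4 | alternative 2 | (S)-5,7-dimethoxy-6-prenyl-4'-(tert-butyldimethylsilyloxy)flavanone | COc1cc2c(c(OC)c1CC=C(C)C)C(=O)C[C@@H](c1ccc(O[Si](C)(C)C(C)(C)C)cc1)O2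
A5 | alternative 2 | (S)-5-[4-(tert-butyldimethylsilyloxy)phenyl]-1-methoxy-5-{[5-methoxy-6-(3-methylbut-2-enyl)pyridazin-3-yl]oxy}pent-1-yn-3-one | COC#CC(=O)C[C@@H](c1ccc(O[Si](C)(C)C(C)(C)C)cc1)Oc1cc(OC)c(CC=C(C)C)nn1
A6 | alternative 3 | (S)-5,4'-bis(tert-butyldimethylsilyloxy)-7-methoxy-6-prenylflavanone | COc1cc2c(c(O[Si](C)(C)C(C)(C)C)c1CC=C(C)C)C(=O)C[C@@H](c1ccc(O[Si](C)(C)C(C)(C)C)cc1)O2
A7 | alternative 3 | 2-diazo-1-{2-[4-(tert-butyldimethylsilyloxy)benzyloxy]-6-(tert-butyldimethylsilyloxy)-4-methoxy-5-(3-methylbut-2-enyl)phenyl}ethanone | [N-]=[N+]=CC(=O)c1c(O[Si](C)(C)C(C)(C)C)c(CC=C(C)C)c(OC)cc1OCc1ccc(O[Si](C)(C)C(C)(C)C)cc1
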